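## Structural features

The target is a flavone: a benzo ring (ring A) fused to a 4-pyranone (ring C), with a 4-hydroxyphenyl ring (ring B) attached at C2 through the single C2–C1' bond. Ring A is substituted everywhere except C8 and carries three contiguous oxygens: a free hydroxyl at C5 that is hydrogen-bonded to the C4 carbonyl, a methyl ether at C6 and the hydrogen sulfate ester at C7. There is no stereocentre, so every selectivity question is positional. The fragile parts are the aryl O–SO3H monoester, which is stable as a salt and towards base but hydrolyses under acid (its own acidity included), and the C2=C3 enone, which can be reduced or opened by strong base. The first difficulty is to tell four oxygens apart: methyl only on O6, sulfate only on O7, free hydroxyls at O5 and O4'. The second is to place the methoxy group at C6 and not at C8, which is decided when ring C is closed. The key step uses the polarised enone C2=C3–C4=O of ring C: an aryl–palladium species delivers its aryl group to the electrophilic β-carbon C2 of a 2-unsubstituted chromone, so ring B arrives last, with its own protecting group, on a ring A/C unit whose oxygen pattern is already settled.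

## Logic of the disconnections

14 ⇒ 12 (through 13). The last bonds cut are O4'–Si and the ionic bond between the sulfate and potassium. The sulfate monoester is the least stable function, so it is carried as its potassium salt and the free acid is released only at the very end. The gain is a stable, purifiable precursor. The demand is that the silyl ether leaves under non-acidic conditions and that the proton exchange is cold and short.

12 ⇒ 11. The O7–S bond is cut. In 11 the 5-hydroxyl is tied to the C4 carbonyl and O4' is silylated, so O7–H is the only hydroxyl free to react. The gain is that no sulfate has to survive earlier steps. The demand is a sulfating agent mild enough to leave O5 and the Si–O bond alone.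

11 ⇒ 10. The two benzylic C–O bonds at O5 and O7 are cut. Both come off in one neutral hydrogenolysis that is orthogonal to the silyl ether on O4'. The gain is that one operation unmasks exactly the two ring-A hydroxyls, of which only one reacts later. The demand is that C2=C3 and the Si–O bond survive the reduction.

10 ⇒ 8 + 9. The C2–C1' bond is cut. C2 is the β-carbon of the ring-C enone, and ring B can be brought in with a protecting group different from those on ring A, so O4' is distinguished from O5 and O7 at no extra cost. The gain is convergence and a ring A/C unit free of ring B. The demand is arylation at C2 and not C3, retention of the flavone oxidation level, and survival of the silyl ether under divalent palladium and O2.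

8 ⇒ 6 (through 7). The O1–C2 and C2–C3 bonds are cut: C2 is a one-carbon unit joined to the acetyl methyl carbon and to the phenol oxygen. The gain is a return to an ortho-hydroxyacetophenone. The demand is that the only free hydroxyl of 6 is the one next to the ring C–H; ring closure can then give only the 6-methoxy isomer. The acid used for closure must spare the benzyl ether beside the carbonyl.

6 ⇒ 5. The O–CH3 bond at the future C6 is cut. In 5 one hydroxyl is chelated to the acetyl carbonyl and the other is not, so the methyl group is placed by this reactivity difference without extra protection. The demand is one equivalent of methylating agent and exclusion of air, since 5 is a hydroquinone.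

5 ⇒ 3 (through 4). The C–O bond at the ring carbon para to the phenol oxygen is cut. That carbon is where a phenoxide attacks peroxodisulfate, so the position is set by mechanism. The acetyl group and both benzyl ethers are already in place, so no Lewis-acid acylation has to be run beside benzyl ethers. No sterically governed C–H borylation is needed either; it could not tell the ring-A C–H from the open C–H bonds of two benzyl groups. The demand is acceptance of modest conversion, with recovery and recycling of 3.

3 ⇒ 1 + 2. Two O–CH2Ph bonds are cut. In 1 the two ortho hydroxyls are equivalent, and the last one left is chelated to the carbonyl, so alkylation stops at the bis-ether. The gain is two commercial materials. The demand is control of stoichiometry to limit a third O-alkylation and C-benzylation.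

## Other disconnections considered

Alternative 1: Ring C is cut at C4a–C4, C4–C3 and O1–C2 into three pieces: 2-iodo-4-methoxy-3,5-bis(methoxymethoxy)phenol A1, 1-(benzyloxy)-4-ethynylbenzene A2 and carbon monoxide A3.
- Forward step: the C–I bond of A1 adds to zerovalent palladium (PdCl2(PPh3)2 as precatalyst, Et2NH as base and solvent), A3 inserts, the acyl–palladium couples with the acetylide of A2, and the amine promotes closure of the ortho-hydroxyaryl ynone to 2-[4-(benzyloxy)phenyl]-6-methoxy-5,7-bis(methoxymethoxy)chromen-4-one A4.
- In favour: three bonds, ring C and ring B are made in one operation. The aryl position is fixed by the alkyne terminus, so there is no C2/C3 question and no flavanone level to correct; on this point it is better than the chosen plan. It also needs no O2 beside an electron-rich boronic acid. The acetal/benzyl pairing gives an endgame of the same length (acid, sulfation, hydrogenolysis), which is equal.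
- Against: A1 is an electron-rich iodide with two ortho substituents. Slow oxidative addition and slow insertion of A3 would leave room for direct coupling to a 2-arylbenzofuran and for five-membered closure to an aurone. A toxic gas is needed. A1 requires a symmetric 3,5-dioxygenated 4-methoxyphenol whose preparation is the costly part of ring A, and the acetals must be kept away from acid throughout.
- Comparison: both plans attach ring B late (equal). Step economy would be equal at best, and probably one or two steps longer because of the phenol.

Alternative 2: The C4–C4a bond is cut, leading back to (Z)-3-[3,5-bis(benzyloxy)-4-methoxyphenoxy]-3-[4-(2,2-dimethylpropanoyloxy)phenyl]prop-2-enoic acid A5.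
- Forward step: the carboxyl group of A5 is activated as a mixed anhydride with (CF3CO)2O, and the acyl carbon attacks an ortho carbon of the aryloxy ring (intramolecular Friedel–Crafts acylation, six-membered closure) to give 4-[5,7-bis(benzyloxy)-6-methoxy-4-oxochromen-2-yl]phenyl 2,2-dimethylpropanoate A6.
- In favour: the aryloxy ring has two equivalent ortho carbons, so the 6-methoxy pattern is unambiguous. No transition metal and no oxidant are used. The aryl group sits at C2 by construction, which is better than the chosen plan on both C2/C3 selectivity and oxidation level. The ester on O4' is removed by mild base after sulfation, equal to the silyl ether.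
- Against: only the isomer of A5 with carboxyl and aryloxy groups cis can close. Addition of a phenol to an arylpropiolate would not secure that geometry, and acid can reverse the addition. The acidic anhydride medium threatens the benzyl ethers, and the very electron-rich ring A could be trifluoroacetylated. A5 again needs the symmetric phenol, so the count would be about two or three steps longer.
- Comparison: ring B is built in before ring C exists, so the chosen plan is better for late variation of ring B.

Alternative 3: The C6–OMe bond is cut on a complete flavone, 2-[4-(benzyloxy)phenyl]-5-hydroxy-6-iodo-7-(methoxymethoxy)chromen-4-one A7, which couples with methanol A8 as its methoxide.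
- Forward step: an Ullmann-type C–O coupling under monovalent copper (CuI, 1,10-phenanthroline, Cs2CO3) gives 2-[4-(benzyloxy)phenyl]-5-hydroxy-6-methoxy-7-(methoxymethoxy)chromen-4-one A9.
- In favour: the whole skeleton comes from cheap 5,7,4'-trioxygenated flavone material, so fewer steps precede the key step; this is better than the chosen plan. The methyl group enters last, which would allow an isotopic label, also better. A9 already has O5 free and O7 and O4' differentiated, so the endgame is equal in length.
- Against: the plan rests on iodination at C6 and not C8 of a 5-hydroxy-7-alkoxyflavone. Both carbons are activated, and the isomers would be hard to assign and separate. The C6–I bond of A7 is flanked on both sides and sits next to an acidic chelated hydroxyl, so hydrodeiodination and slow coupling are to be expected. Hot carbonate and methoxide can open ring C and re-close it through the other ortho oxygen, moving a 6-substituent to C8.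
- Comparison: the chosen plan fixes O6 before ring C exists and so carries no such positional risk. The alternative is shorter on paper but rests on two uncertain selectivities instead of one.

Key step: step 5

Assumption: the target is taken as the drawn hydrogen sulfate (free acid); because aryl hydrogen sulfates hydrolyse under their own acidity, the acid is released only in the last operation, and 13 is the storable form.

Remark: routes that build the acetophenone from a benzyl-protected 2-methoxyresorcinol were set aside, because iridium-catalysed C–H borylation would also attack the unhindered meta and para C–H bonds of the benzyl groups and BF3-promoted acetylation endangers aryl benzyl ethers.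

## Route

Step 1
Reactants: 1 1-(2,4,6-trihydroxyphenyl)ethanone; 2 benzyl bromide (2.1 equiv)
Product: 3 1-[2,4-bis(benzyloxy)-6-hydroxyphenyl]ethanone
Conditions: K2CO3 (2.2 equiv), DMF, 25 °C
Reagents that add atoms: none
Why: Williamson etherification; after the para hydroxyl and one ortho hydroxyl are benzylated, the remaining ortho hydroxyl is chelated to the acetyl carbonyl and is the least nucleophilic, so alkylation should stop at the bis-ether.

Step 2
Reactants: 3 1-[2,4-bis(benzyloxy)-6-hydroxyphenyl]ethanone
Product: 5 1-[2,4-bis(benzyloxy)-3,6-dihydroxyphenyl]ethanone, via potassium 3-acetyl-2,6-bis(benzyloxy)-4-hydroxyphenyl sulfate 4 (not isolated)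
Conditions: K2S2O8 (1.2 equiv), aq KOH, pyridine, 15–20 °C; then aq HCl, 80 °C, N2
Reagents that add atoms: potassium peroxodisulfate, [K+].[K+].[O-]S(=O)(=O)OOS(=O)(=O)[O-]
Why: Elbs persulfate oxidation: the phenoxide of 3 attacks a peroxide oxygen through its para carbon (C3, between the two benzyloxy groups) to give aryl sulfate 4, and acid hydrolysis with S–O cleavage releases hydroquinone 5. The para position follows from the mechanism; conversion should be modest and unreacted 3 is recovered.

Step 3
Reactants: 5 1-[2,4-bis(benzyloxy)-3,6-dihydroxyphenyl]ethanone
Product: 6 1-[2,4-bis(benzyloxy)-6-hydroxy-3-methoxyphenyl]ethanone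
Conditions: MeI (1.1 equiv), K2CO3 (1.1 equiv), acetone, 25–40 °C, N2
Reagents that add atoms: iodomethane, CI
Why: Williamson methylation; the 6-hydroxyl is chelated to the acetyl carbonyl, so one equivalent of MeI should alkylate only the hydroquinone hydroxyl at C3, which becomes O6 of the flavone.

Step 4
Reactants: 6 1-[2,4-bis(benzyloxy)-6-hydroxy-3-methoxyphenyl]ethanone
Product: 8 5,7-bis(benzyloxy)-6-methoxychromen-4-one, via (E)-1-[2,4-bis(benzyloxy)-6-hydroxy-3-methoxyphenyl]-3-(dimethylamino)prop-2-en-1-one 7 (not isolated)
Conditions: Me2NCH(OMe)2, toluene, 100 °C; evaporate; then conc. HCl, CH2Cl2, 25 °C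
Reagents that add atoms: N,N-dimethylformamide dimethyl acetal, COC(OC)N(C)C
Why: Condensation of the acetyl methyl group with the formamide acetal gives enaminone 7; acid then promotes conjugate addition of the phenol oxygen and loss of dimethylamine, closing ring C (enaminone route to chromones). The only free hydroxyl of 6 lies next to the ring C–H, so the methoxy group can end only at C6.

Step 5
Reactants: 8 5,7-bis(benzyloxy)-6-methoxychromen-4-one; 9 [4-(tert-butyldimethylsilyloxy)phenyl]boronic acid (2 equiv)
Product: 10 5,7-bis(benzyloxy)-2-[4-(tert-butyldimethylsilyloxy)phenyl]-6-methoxychromen-4-one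
Conditions: Pd(O2CCF3)2 (10 mol %), 2,2'-bipyridine (12 mol %), O2 (1 atm), DMF, 80 °C
Reagents that add atoms: none
Why: Oxidative Heck arylation of an enone: transmetalation of 9 to the bipyridine complex of divalent palladium gives an aryl–palladium species that coordinates C2=C3 of 8 and inserts with the aryl group going to C2, the electron-poor β-carbon, while palladium ends at C3 as the carbon-bound enolate. Because insertion is syn, H–C2 lies anti to palladium; the enolate therefore passes through its oxygen-bound form to the other face, after which syn β-hydride elimination restores C2=C3 and gives 10. The palladium hydride is returned to divalent palladium by O2 (through zerovalent palladium), so only boric acid and water form beside 10. The closest known reactions are the oxidative Heck arylation of chromones, coumarins and cyclic enones with arylboronic acids and the palladium-catalysed conjugate addition of arylboronic acids to chromones. No ring is closed and no stereocentre is created. C2 is preferred over C3 because the aryl–palladium bond adds with the polarity of the vinylogous ester, and the chelating bipyridine disfavours competing electrophilic palladation at the nucleophilic C3. The flavone level is secured by the aprotic medium and O2, which disfavour protonolysis of the enolate, and any flavanone formed should be dehydrogenated by the same catalyst. In 8 both ring-A oxygens are benzyl ethers and in 9 the phenol is silylated, so no phenoxide binds the catalyst and C2=C3 is the only alkene present.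

Step 6
Reactants: 10 5,7-bis(benzyloxy)-2-[4-(tert-butyldimethylsilyloxy)phenyl]-6-methoxychromen-4-one
Product: 11 2-[4-(tert-butyldimethylsilyloxy)phenyl]-5,7-dihydroxy-6-methoxychromen-4-one
Conditions: H2 (1 atm), Pd/C (10 wt % Pd), EtOAc–THF, 25 °C
Reagents that add atoms: none
Why: Hydrogenolysis of the two aryl benzyl ethers; the neutral aprotic medium should keep the aryl silyl ether, and the cross-conjugated C2=C3 of a flavone is not expected to be reduced at 1 atm.

Step 7
Reactants: 11 2-[4-(tert-butyldimethylsilyloxy)phenyl]-5,7-dihydroxy-6-methoxychromen-4-one
Product: 12 potassium 2-[4-(tert-butyldimethylsilyloxy)phenyl]-5-hydroxy-6-methoxy-4-oxochromen-7-yl sulfate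
Conditions: SO3·pyridine (3 equiv), pyridine, 25 °C; then aq KHCO3 to pH 8; C18 silica
Reagents that add atoms: sulfur trioxide–pyridine complex, O=S(=O)([O-])[n+]1ccccc1; potassium hydrogen carbonate, [K+].OC([O-])=O
Why: O-sulfation with an amine–SO3 complex; the 5-hydroxyl is locked in a hydrogen bond to C4=O and O4' is silylated, so only the 7-hydroxyl should react. Neutralisation with KHCO3 gives the stable potassium salt.

Step 8
Reactants: 12 potassium 2-[4-(tert-butyldimethylsilyloxy)phenyl]-5-hydroxy-6-methoxy-4-oxochromen-7-yl sulfate
Product: 14 5-hydroxy-2-(4-hydroxyphenyl)-6-methoxy-4-oxochromen-7-yl hydrogen sulfate (hispidulin 7-sulfate), via potassium 5-hydroxy-2-(4-hydroxyphenyl)-6-methoxy-4-oxochromen-7-yl sulfate 13 (not isolated)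
Conditions: NH4F (3 equiv), MeOH, 25 °C; evaporate; C18 pad; then sulfonic acid resin (H+ form), H2O, 0 °C; freeze-dry
Reagents that add atoms: none
Why: Fluoride cleaves the aryl silyl ether under near-neutral conditions that leave the sulfate monoester anion untouched, and the by-products are volatile. Cold passage over the acid resin exchanges potassium for a proton, and immediate freeze-drying limits acid-catalysed hydrolysis of the O–S bond.

## Compound list

1 | 1-(2,4,6-trihydroxyphenyl)ethanone | CC(=O)c1c(O)cc(O)cc1O | starting material
2 | benzyl bromide | BrCc1ccccc1 | starting material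
3 | 1-[2,4-bis(benzyloxy)-6-hydroxyphenyl]ethanone | CC(=O)c1c(O)cc(OCc2ccccc2)cc1OCc1ccccc1 | intermediate
4 | potassium 3-acetyl-2,6-bis(benzyloxy)-4-hydroxyphenyl sulfate | CC(=O)c1c(O)cc(OCc2ccccc2)c(OS(=O)(=O)[O-])c1OCc1ccccc1.[K+] | intermediate (not isolated)
5 | 1-[2,4-bis(benzyloxy)-3,6-dihydroxyphenyl]ethanone | CC(=O)c1c(O)cc(OCc2ccccc2)c(O)c1OCc1ccccc1 | intermediate
6 | 1-[2,4-bis(benzyloxy)-6-hydroxy-3-methoxyphenyl]ethanone | CC(=O)c1c(O)cc(OCc2ccccc2)c(OC)c1OCc1ccccc1 | intermediate
7 | (E)-1-[2,4-bis(benzyloxy)-6-hydroxy-3-methoxyphenyl]-3-(dimethylamino)prop-2-en-1-one | CN(C)/C=C/C(=O)c1c(O)cc(OCc2ccccc2)c(OC)c1OCc1ccccc1 | intermediate (not isolated)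
8 | 5,7-bis(benzyloxy)-6-methoxychromen-4-one | COc1c(OCc2ccccc2)cc2occc(=O)c2c1OCc1ccccc1 | intermediate
9 | [4-(tert-butyldimethylsilyloxy)phenyl]boronic acid | CC(C)(C)[Si](C)(C)Oc1ccc(B(O)O)cc1 | starting material
10 | 5,7-bis(benzyloxy)-2-[4-(tert-butyldimethylsilyloxy)phenyl]-6-methoxychromen-4-one | COc1c(OCc2ccccc2)cc2oc(-c3ccc(O[Si](C)(C)C(C)(C)C)cc3)cc(=O)c2c1OCc1ccccc1 | intermediate
11 | 2-[4-(tert-butyldimethylsilyloxy)phenyl]-5,7-dihydroxy-6-methoxychromen-4-one | COc1c(O)cc2oc(-c3ccc(O[Si](C)(C)C(C)(C)C)cc3)cc(=O)c2c1O | intermediate
12 | potassium 2-[4-(tert-butyldimethylsilyloxy)phenyl]-5-hydroxy-6-methoxy-4-oxochromen-7-yl sulfate | COc1c(OS(=O)(=O)[O-])cc2oc(-c3ccc(O[Si](C)(C)C(C)(C)C)cc3)cc(=O)c2c1O.[K+] | intermediate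
13 | potassium 5-hydroxy-2-(4-hydroxyphenyl)-6-methoxy-4-oxochromen-7-yl sulfate | COc1c(OS(=O)(=O)[O-])cc2oc(-c3ccc(O)cc3)cc(=O)c2c1O.[K+] | intermediate (not isolated)
14 | 5-hydroxy-2-(4-hydroxyphenyl)-6-methoxy-4-oxochromen-7-yl hydrogen sulfate (hispidulin 7-sulfate) | COc1c(OS(=O)(=O)O)cc2oc(-c3ccc(O)cc3)cc(=O)c2c1O | target

## Step count and least certain steps

Total step count: 8. Longest linear sequence: 8 steps (1 → 14); 9 is used as purchased and enters at step 5.

**Step 5 (key step).**
- Risk: the aryl–palladium species may be consumed by protodeboronation, homocoupling and oxidation to the phenol faster than it inserts into the electron-rich, 5-alkoxylated enone. The reaction may also stop at the flavanone level, and the silyl ether may be partly lost in warm DMF. Desilylated material could be returned to 10 with TBSCl and imidazole, since O4' would then be the only free hydroxyl.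
- Fallback: this sets out from 8 and 9 and separates carbon–carbon bond formation from oxidation. A base-free 1,4-addition catalysed by [Rh(OH)(cod)]2 in dioxane–water at 60 °C should give racemic 5,7-bis(benzyloxy)-2-[4-(tert-butyldimethylsilyloxy)phenyl]-6-methoxychroman-4-one F1. Dehydrogenation of this flavanone with DDQ in dioxane at 100 °C then returns to the route at 10.

**Step 2.**
- Risk: low conversion, because peroxodisulfate decomposes and oxidises the hydroquinone product while the lipophilic phenoxide is poorly soluble; over-oxidation to the quinone is also possible.
- Fallback: this sets out from 2 and builds the oxygen pattern on a symmetric phenol instead; it is two steps longer.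
  - Purchased methyl 3,5-dihydroxy-4-methoxybenzoate F2 is benzylated with 2 (K2CO3, DMF) to methyl 3,5-bis(benzyloxy)-4-methoxybenzoate F3.
  - F3 is reduced with LiAlH4 in THF to [3,5-bis(benzyloxy)-4-methoxyphenyl]methanol F4 and oxidised with MnO2 in CH2Cl2 to 3,5-bis(benzyloxy)-4-methoxybenzaldehyde F5.
  - Baeyer–Villiger oxidation with mCPBA gives 3,5-bis(benzyloxy)-4-methoxyphenyl formate F6, which K2CO3 in MeOH cleaves to 3,5-bis(benzyloxy)-4-methoxyphenol F7.
  - The two ortho positions of F7 are equivalent. A Lewis-acid-free Friedel–Crafts acetylation with the mixed anhydride from AcOH and (CF3CO)2O (CH2Cl2, 0 to 25 °C), followed by K2CO3 in MeOH to cleave any O-acetate, returns to the route at 6.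

**Step 7.**
- Risk: competing sulfation of the chelated 5-hydroxyl, or sluggish reaction at the 7-hydroxyl, which is flanked by the methoxy group; slow loss of the silyl group during a long reaction in pyridine.
- Fallback: this sets out from 11 and carries the sulfate as a neutral, chromatographable diester. Treatment with 2,2,2-trichloroethyl chlorosulfate, Et3N and DMAP in THF should give 2-[4-(tert-butyldimethylsilyloxy)phenyl]-5-hydroxy-6-methoxy-4-oxochromen-7-yl 2,2,2-trichloroethyl sulfate F8, which can be purified on silica. Reductive cleavage with Zn and HCO2NH4 in MeOH gives ammonium 2-[4-(tert-butyldimethylsilyloxy)phenyl]-5-hydroxy-6-methoxy-4-oxochromen-7-yl sulfate F9. Evaporation from aqueous KHCO3 exchanges ammonium for potassium and returns to the route at 12.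

**Step 8.**
- Risk: acid-catalysed hydrolysis of the O–S bond during proton exchange and concentration, with loss of the sulfate group.
- Fallback: this sets out from 13 and replaces exchange on an acidic resin by a stoichiometric salt metathesis, so that no excess acid meets the ester. Ba(OAc)2 converts 13 into barium bis[5-hydroxy-2-(4-hydroxyphenyl)-6-methoxy-4-oxochromen-7-yl sulfate] F10, freed from potassium acetate on C18 silica. Exactly one equivalent of dilute H2SO4 at 0 °C precipitates BaSO4, and filtration and freeze-drying return to the route at 14.

## Further compounds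

F1 | step 5 | 5,7-bis(benzyloxy)-2-[4-(tert-butyldimethylsilyloxy)phenyl]-6-methoxychroman-4-one (racemic) | COc1c(OCc2ccccc2)cc2c(c1OCc1ccccc1)C(=O)CC(c1ccc(O[Si](C)(C)C(C)(C)C)cc1)O2
F2 | step 2 | methyl 3,5-dihydroxy-4-methoxybenzoate (purchased) | COC(=O)c1cc(O)c(OC)c(O)c1
F3 | step 2 | methyl 3,5-bis(benzyloxy)-4-methoxybenzoate | COC(=O)c1cc(OCc2ccccc2)c(OC)c(OCc2ccccc2)c1
F4 | step 2 | [3,5-bis(benzyloxy)-4-methoxyphenyl]methanol | COc1c(OCc2ccccc2)cc(CO)cc1OCc1ccccc1
F5 | step 2 | 3,5-bis(benzyloxy)-4-methoxybenzaldehyde | COc1c(OCc2ccccc2)cc(C=O)cc1OCc1ccccc1
F6 | step 2 | 3,5-bis(benzyloxy)-4-methoxyphenyl formate | COc1c(OCc2ccccc2)cc(OC=O)cc1OCc1ccccc1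
F7 | step 2 | 3,5-bis(benzyloxy)-4-methoxyphenol | COc1c(OCc2ccccc2)cc(O)cc1OCc1ccccc1
F8 | step 7 | 2-[4-(tert-butyldimethylsilyloxy)phenyl]-5-hydroxy-6-methoxy-4-oxochromen-7-yl 2,2,2-trichloroethyl sulfate | COc1c(OS(=O)(=O)OCC(Cl)(Cl)Cl)cc2oc(-c3ccc(O[Si](C)(C)C(C)(C)C)cc3)cc(=O)c2c1O
F9 | step 7 | ammonium 2-[4-(tert-butyldimethylsilyloxy)phenyl]-5-hydroxy-6-methoxy-4-oxochromen-7-yl sulfate | COc1c(OS(=O)(=O)[O-])cc2oc(-c3ccc(O[Si](C)(C)C(C)(C)C)cc3)cc(=O)c2c1O.[NH4+]
F10 | step 8 | barium bis[5-hydroxy-2-(4-hydroxyphenyl)-6-methoxy-4-oxochromen-7-yl sulfate] | COc1c(OS(=O)(=O)[O-])cc2oc(-c3ccc(O)cc3)cc(=O)c2c1O.COc1c(OS(=O)(=O)[O-])cc2oc(-c3ccc(O)cc3)cc(=O)c2c1O.[Ba+2]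
A1 | alternative 1 | 2-iodo-4-methoxy-3,5-bis(methoxymethoxy)phenol | COCOc1cc(O)c(I)c(OCOC)c1OC
A2 | alternative 1 | 1-(benzyloxy)-4-ethynylbenzene | C#Cc1ccc(OCc2ccccc2)cc1
A3 | alternative 1 | carbon monoxide | [C-]#[O+]
A4 | alternative 1 | 2-[4-(benzyloxy)phenyl]-6-methoxy-5,7-bis(methoxymethoxy)chromen-4-one | COCOc1cc2oc(-c3ccc(OCc4ccccc4)cc3)cc(=O)c2c(OCOC)c1OC
A5 | alternative 2 | (Z)-3-[3,5-bis(benzyloxy)-4-methoxyphenoxy]-3-[4-(2,2-dimethylpropanoyloxy)phenyl]prop-2-enoic acid | OC(=O)/C=C(\Oc1cc(OCc2ccccc2)c(OC)c(OCc2ccccc2)c1)c1ccc(OC(=O)C(C)(C)C)cc1
A6 | alternative 2 | 4-[5,7-bis(benzyloxy)-6-methoxy-4-oxochromen-2-yl]phenyl 2,2-dimethylpropanoate | COc1c(OCc2ccccc2)cc2oc(-c3ccc(OC(=O)C(C)(C)C)cc3)cc(=O)c2c1OCc1ccccc1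
A7 | alternative 3 | 2-[4-(benzyloxy)phenyl]-5-hydroxy-6-iodo-7-(methoxymethoxy)chromen-4-one | COCOc1cc2oc(-c3ccc(OCc4ccccc4)cc3)cc(=O)c2c(O)c1I
A8 | alternative 3 | methanol | CO
A9 | alternative 3 | 2-[4-(benzyloxy)phenyl]-5-hydroxy-6-methoxy-7-(methoxymethoxy)chromen-4-one | COCOc1cc2oc(-c3ccc(OCc4ccccc4)cc3)cc(=O)c2c(O)c1OC
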